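**Plan**

Ring numbering throughout: C1 ketone, C2 (alkene carbon bearing CH2OH), C3, C4, C5 (quaternary: CH3 and 4-methylpent-3-enyl), C6 (enol ester arm), C7 (acetonyl arm).
Enabling feature: along CH3C(=O)–CH2–C7–C6–CH=CH–O the ketone carbon and the oxygen-bearing vinyl carbon are 1,6-related. Both arms stand on one face of the seven-membered ring, so they are the two halves of a C=C bond cut out of a cyclohexene cis-fused at C6–C7.
Retrosynthetic cuts, in order: silyl ether and acyl–O bond of the enol ester; reconnection of the two arm carbonyl carbons to a 1-methyl-2-silyloxycyclohexene; the C7–CH2 and C6–CH2 bonds ([4+2]); then C1–C2 and C4–C5 of the seven-membered ring ((4+3)).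
Forward order: the cycloheptadiene forms first from a geranial-derived triene and a vinyldiazoacetate and is adjusted to the cross-conjugated dienone. The six-membered ring is then closed on C6=C7 and opened again by ozonolysis, and the senecioate goes on last.
Stereochemistry: C5 comes from a chiral dirhodium catalyst acting on the E alkene of geranial. C6 and C7 come from suprafacial cycloaddition (cis) on the face carrying the C5 methyl. The E enol ester comes from the steric bias in the O-acylation.

Key step: step 10

Assumption: Rh2(PTAD)4 is taken as whichever antipode delivers the (S) quaternary carbon from the (E)-triene.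

**Step 1**
Reactants: 1 geranial (geometrically pure E)
Product: 2 (3E)-4,8-dimethylnona-1,3,7-triene
Conditions: Ph3PCH3Br, KOt-Bu, THF, 0 °C → rt
Reagents that add atoms: methyltriphenylphosphonium bromide, C[P+](c1ccccc1)(c1ccccc1)c1ccccc1.[Br-]
Why: Wittig methylenation of the enal is fast at 0 °C and does not touch the trisubstituted E alkene, whose geometry later translates into the configuration at C5.

**Step 2**
Reactants: 3 methyl acetoacetate
Product: 4 methyl 2-diazo-3-oxobutanoate
Conditions: p-ABSA, Et3N, MeCN, 0 °C → rt
Reagents that add atoms: 4-acetamidobenzenesulfonyl azide (p-ABSA), CC(=O)Nc1ccc(cc1)S(=O)(=O)N=[N+]=[N-]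
Why: Regitz diazo transfer to the doubly activated methylene of a β-keto ester needs only a tertiary amine base.

**Step 3**
Reactants: 4 methyl 2-diazo-3-oxobutanoate
Product: 5 methyl 2-diazo-3-hydroxybutanoate (racemic)
Conditions: NaBH4, MeOH, 0 °C
Reagents that add atoms: none
Why: Chemoselective borohydride reduction of the ketone, the ester and the acceptor-stabilised diazo group being inert at 0 °C; the new carbinol centre is racemic and disappears in step 4.

**Step 4**
Reactants: 5 methyl 2-diazo-3-hydroxybutanoate
Product: 6 methyl 2-diazobut-3-enoate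
Conditions: POCl3, Et3N, CH2Cl2, 0 °C
Reagents that add atoms: none
Why: Dehydration by O-phosphorylation and amine-induced E2 elimination is the standard entry to the parent vinyldiazoacetate, which is kept cold and used at once because it slowly electrocyclises to a pyrazole.

**Step 5**
Reactants: 2 (3E)-4,8-dimethylnona-1,3,7-triene; 6 methyl 2-diazobut-3-enoate
Product: 8 methyl (4S)-4-methyl-4-(4-methylpent-3-enyl)cyclohepta-1,5-diene-1-carboxylate, via cis-divinylcyclopropane 7 (not isolated)
Conditions: Rh2(PTAD)4 (1 mol %, enantiomer matched to the required C5 configuration), slow addition of 6 to excess 2, hexanes, −25 °C → reflux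
Reagents that add atoms: none
Why: Formal (4+3) cycloaddition by tandem cyclopropanation/Cope rearrangement: the rhodium-bound donor/acceptor vinylcarbene attacks only the monosubstituted alkene of 2, the chiral carboxylate ligands set the configuration of 7, and its boat-shaped [3,3] shift transfers this, through the E geometry of the trisubstituted alkene, to the quaternary carbon C5 (S).

**Step 6**
Reactants: 8 cycloheptadiene ester
Product: 9 [(4S)-4-methyl-4-(4-methylpent-3-enyl)cyclohepta-1,5-dien-1-yl]methanol
Conditions: DIBAL-H (2.5 equiv), CH2Cl2, −78 → 0 °C; Rochelle salt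
Reagents that add atoms: none
Why: 1,2-Reduction of an α,β-unsaturated ester with DIBAL-H stops cleanly at the allylic alcohol and leaves the three unactivated alkenes and C5 untouched.

**Step 7**
Reactants: 9 allylic alcohol
Product: 10 tert-butyldimethylsilyl ether of 9
Conditions: TBSCl, imidazole, CH2Cl2, rt
Reagents that add atoms: tert-butyldimethylsilyl chloride, CC(C)(C)[Si](C)(C)Cl
Why: Standard imidazole-promoted silylation of a primary alcohol; the TBS ether tolerates every later step and is the last group to be removed.

**Step 8**
Reactants: 10 silyl ether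
Product: 11 (5S)-2-(tert-butyldimethylsilyloxymethyl)-5-methyl-5-(4-methylpent-3-enyl)cyclohepta-2,6-dien-1-one
Conditions: Rh2(cap)4 (1 mol %), t-BuOOH, K2CO3, CH2Cl2, rt
Reagents that add atoms: tert-butyl hydroperoxide, CC(C)(C)OO
Why: Dirhodium caprolactamate/TBHP allylic oxidation works by hydrogen abstraction at the weakest C–H bond, here the doubly allylic C1–H2, and, as with the 1,4-dienes obtained by Birch reduction, oxygenation at the central carbon gives the cross-conjugated dienone while the stronger allylic C–H bonds of the side chain react more slowly.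

**Step 9**
Reactants: 12 3-methylbut-3-en-2-one (methyl isopropenyl ketone)
Product: 13 2-methyl-3-(tert-butyldimethylsilyloxy)buta-1,3-diene
Conditions: TBSOTf, Et3N, Et2O, 0 °C
Reagents that add atoms: tert-butyldimethylsilyl triflate, CC(C)(C)[Si](C)(C)OS(=O)(=O)C(F)(F)F
Why: Soft enolisation with silyl triflate and triethylamine; the acetyl methyl group carries the only α-hydrogens, so a single cross-conjugated 2-silyloxydiene results.

**Step 10**
Reactants: 11 cross-conjugated dienone; 13 silyloxydiene
Product: 14 cis-fused bicyclo[5.4.0]undecadienone (5S,6S,7R): new ring C7–CH2–C(CH3)=C(OTBS)–CH2–C6, both new C–C bonds on the face of the C5 methyl, both fusion hydrogens on the opposite face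
Conditions: AlBr3/AlMe3 (5:1, 0.3 equiv), 13 (2 equiv), toluene/CH2Cl2, −40 → −10 °C; cold pyridine, then aq. NaHCO3
Reagents that add atoms: none
Why: The aluminium Lewis acid binds the C1 carbonyl oxygen on the side of C7–H, lowers the LUMO of the dienone, and diene 13 then adds across C6=C7 in a concerted but markedly asynchronous [4π+2π] cycloaddition in which the C6–CH2 bond is formed ahead of the C7–CH2 bond. The closest known reaction type is the mixed AlBr3/AlMe3-promoted Diels–Alder reaction of 2-silyloxydienes with cycloalkenones that carry a quaternary γ-carbon, where AlMe3 removes traces of HBr and thereby protects silyl enol ether, silyl ether and side-chain alkene. The one new ring, the cyclohexene, closes in a single suprafacial–suprafacial event that joins both diene termini to the Z-configured ring alkene, so the fusion is cis. C7 is therefore set relative to C6 by the suprafacial rule, and C6 is set relative to C5 by approach of the diene to the face that carries the C5 methyl group, the longer 4-methylpentenyl chain taking the pseudoaxial position anti to the forming C6–C bond. Regiochemistry is set by the silyloxy donor, which outweighs the methyl group and makes the CH2 terminus next to it the nucleophilic end that pairs with the β-carbon C6, so that the methyl-bearing carbon ends on the C7 side. Site selectivity is needed between two enone arms and rests on C2 being fully substituted and flanked by the bulky CH2OTBS group whereas C7 bears only hydrogen, and the low temperature with a cold basic quench keeps the kinetic cis fusion from epimerising at C7.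

**Step 11**
Reactants: 14 bicyclic silyl enol ether
Product: 16 keto acid (5S,6S,7R): C7–CH2C(=O)CH3 and C6–CH2CO2H on the silyl-protected cycloheptenone, via silyl ester 15 (not isolated)
Conditions: O3 (1.0 equiv, titrated solution), CH2Cl2/MeOH, −78 °C; Me2S, −78 °C → rt; aq. NaHCO3, then pH 4
Reagents that add atoms: ozone, [O-][O+]=O
Why: Ozonolysis of a silyl enol ether: the tetrasubstituted, oxygen-substituted alkene is the most electron-rich π bond and should consume the single equivalent of ozone ahead of the trisubstituted side-chain alkene and the electron-poor enone, giving the methyl ketone on the C7 arm and silyl ester 15 on the C6 arm, which hydrolyses during the bicarbonate work-up without touching C6 or C7.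

**Step 12**
Reactants: 16 keto acid
Product: 17 S-ethyl thioester of 16
Conditions: EtSH, DCC, DMAP (cat.), CH2Cl2, 0 °C → rt
Reagents that add atoms: ethanethiol, CCS
Why: Steglich-type carbodiimide coupling with a thiol proceeds under near-neutral conditions that do not enolise C7, and the α-branched enone is only a poor and reversible thiol acceptor.

**Step 13**
Reactants: 17 thioester
Product: 18 keto aldehyde (5S,6S,7R): C6–CH2CHO, C7–CH2C(=O)CH3
Conditions: Et3SiH, 10% Pd/C, acetone, rt
Reagents that add atoms: none
Why: Fukuyama reduction (oxidative addition of palladium into the C–S bond, then hydride transfer from the silane) stops at the aldehyde and leaves both ketones, the hindered alkenes and the silyl ether alone.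

**Step 14**
Reactants: 18 keto aldehyde; 19 3-methylbut-2-enoyl chloride
Product: 20 silyl-protected (E)-enol senecioate (5S,6S,7R)
Conditions: Et3N, DMAP (cat.), CH2Cl2, −20 °C → rt, slow addition of 19
Reagents that add atoms: none
Why: DMAP-catalysed O-acylation of the aldehyde enol: under amine base only the aldehyde is enolised at a useful rate, the ketones and C7–H stay untouched, and the bulky C6 substituent takes the position trans to the acyloxy group, which gives the E enol ester.

**Step 15**
Reactants: 20 silyl-protected enol ester
Product: 21 target, (5S,6S,7R)-2-(hydroxymethyl)-5-methyl-5-(4-methylpent-3-enyl)-6-[(E)-2-(3-methylbut-2-enoyloxy)vinyl]-7-(2-oxopropyl)cyclohept-2-en-1-one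
Conditions: HF·pyridine, pyridine, THF, 0 °C
Reagents that add atoms: none
Why: Fluoride-driven cleavage of a primary TBS ether under buffered, weakly acidic conditions spares the enol ester, the enone and the epimerisable C7 centre.

**Compound list**

1 | geranial, (2E)-3,7-dimethylocta-2,6-dienal | CC(C)=CCC/C(C)=C/C=O | starting material
2 | (3E)-4,8-dimethylnona-1,3,7-triene | CC(C)=CCC/C(C)=C/C=C | intermediate
3 | methyl acetoacetate | COC(=O)CC(C)=O | starting material
4 | methyl 2-diazo-3-oxobutanoate | COC(=O)C(=[N+]=[N-])C(C)=O | intermediate
5 | methyl 2-diazo-3-hydroxybutanoate (racemic) | COC(=O)C(=[N+]=[N-])C(C)O | intermediate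
6 | methyl 2-diazobut-3-enoate | COC(=O)C(=[N+]=[N-])C=C | intermediate
7 | methyl (1R,2R)-2-[(1E)-2,6-dimethylhepta-1,5-dienyl]-1-vinylcyclopropane-1-carboxylate, vinyl and dienyl groups cis | COC(=O)[C@@]1(C=C)C[C@@H]1/C=C(\C)CCC=C(C)C | intermediate
8 | methyl (4S)-4-methyl-4-(4-methylpent-3-enyl)cyclohepta-1,5-diene-1-carboxylate | COC(=O)C1=CC[C@](C)(CCC=C(C)C)C=CC1 | intermediate
9 | [(4S)-4-methyl-4-(4-methylpent-3-enyl)cyclohepta-1,5-dien-1-yl]methanol | OCC1=CC[C@](C)(CCC=C(C)C)C=CC1 | intermediate
10 | tert-butyldimethylsilyl ether of 9 | CC(C)(C)[Si](C)(C)OCC1=CC[C@](C)(CCC=C(C)C)C=CC1 | intermediate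
11 | (5S)-2-(tert-butyldimethylsilyloxymethyl)-5-methyl-5-(4-methylpent-3-enyl)cyclohepta-2,6-dien-1-one | O=C1C(CO[Si](C)(C)C(C)(C)C)=CC[C@](C)(CCC=C(C)C)C=C1 | intermediate
12 | 3-methylbut-3-en-2-one (methyl isopropenyl ketone) | CC(=C)C(C)=O | starting material
13 | 2-methyl-3-(tert-butyldimethylsilyloxy)buta-1,3-diene | C=C(C)C(=C)O[Si](C)(C)C(C)(C)C | intermediate
14 | cis-fused bicyclo[5.4.0] silyl enol ether (5S,6S,7R), cyclohexene C7–CH2–C(CH3)=C(OTBS)–CH2–C6 | C1[C@H]2C(=O)C(CO[Si](C)(C)C(C)(C)C)=CC[C@](C)(CCC=C(C)C)[C@H]2CC(O[Si](C)(C)C(C)(C)C)=C1C | intermediate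
15 | tert-butyldimethylsilyl ester of keto acid 16 | CC(=O)C[C@H]1C(=O)C(CO[Si](C)(C)C(C)(C)C)=CC[C@](C)(CCC=C(C)C)[C@H]1CC(=O)O[Si](C)(C)C(C)(C)C | intermediate
16 | keto acid (5S,6S,7R), C6–CH2CO2H and C7–CH2C(=O)CH3 | CC(=O)C[C@H]1C(=O)C(CO[Si](C)(C)C(C)(C)C)=CC[C@](C)(CCC=C(C)C)[C@H]1CC(=O)O | intermediate
17 | S-ethyl thioester of 16 | CC(=O)C[C@H]1C(=O)C(CO[Si](C)(C)C(C)(C)C)=CC[C@](C)(CCC=C(C)C)[C@H]1CC(=O)SCC | intermediate
18 | keto aldehyde (5S,6S,7R), C6–CH2CHO | CC(=O)C[C@H]1C(=O)C(CO[Si](C)(C)C(C)(C)C)=CC[C@](C)(CCC=C(C)C)[C@H]1CC=O | intermediate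
19 | 3-methylbut-2-enoyl chloride (senecioyl chloride) | CC(C)=CC(=O)Cl | starting material
20 | silyl-protected (E)-enol senecioate (5S,6S,7R) | CC(=O)C[C@H]1C(=O)C(CO[Si](C)(C)C(C)(C)C)=CC[C@](C)(CCC=C(C)C)[C@H]1/C=C/OC(=O)C=C(C)C | intermediate
21 | CNP0247522.1 | CC(=O)C[C@H]1C(=O)C(CO)=CC[C@](C)(CCC=C(C)C)[C@H]1/C=C/OC(=O)C=C(C)C | target

**Step count**

Total: 15 steps. Longest linear sequence: 13 steps (3 → 4 → 5 → 6 → 8 → 9 → 10 → 11 → 14 → 16 → 17 → 18 → 20 → 21).

**Steps most likely to fail**

**Step 10.**
- The diene may add to the C2=C3 arm, whose β-carbon C3 is not neopentyl, instead of C6=C7.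
- The two faces next to C5 differ only beyond the first carbon of each substituent, so facial discrimination may be weak.
- Bond formation at the crowded C6 may be slow.
- The Lewis acid may epimerise the cis fusion at C7.

Fallback, from 11 and 13 back to 14: control is moved from the substrate to a chiral catalyst. The catalyst is a proline-derived cationic oxazaborolidine activated by AlBr3 or triflimide, a known catalyst class for cyclic enones with 2-silyloxydienes. Besides binding the carbonyl oxygen, it holds the α-C–H of the reacting enone arm through a C–H···O contact. Only C7 offers such a hydrogen, so only C6=C7 is placed over the shielding aryl group. The catalyst antipode that covers the face of the 4-methylpentenyl chain reinforces the substrate bias, and the matched antipode is found by running both. This fallback makes no compound that the list does not hold (F0).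

**Step 14.**
- The 1,6-keto aldehyde may undergo intramolecular aldol reaction.
- γ-Deprotonation of the acyl donor by the amine may move the ester double bond out of conjugation.
- E/Z control may be incomplete.
- Base may cause drift at C7.

Fallback, from 18 and 19 back to 20: no enolate is made. The acid chloride is added across the aldehyde C=O with catalytic ZnCl2 (CH2Cl2, −10 °C), a reaction that ketones do not undergo. This should give the 1-chloroalkyl senecioate F1, a mixture at the chlorine-bearing carbon. Dehydrochlorination with a hindered amine (2,4,6-collidine, warm MeCN) then gives 20. Loss of HCl from the least crowded rotamer should place C6 trans to the acyloxy group.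

**Step 11.**
- Ozone is poorly discriminating, so the side-chain alkene may be cleaved alongside or after the enol ether.

Fallback, from 14 back to 18, bypassing 16 and 17:
1. Rubottom oxidation with dimethyldioxirane (acetone/CH2Cl2, −78 °C), a far more selective electrophile, should give the silyloxy epoxide F2.
2. Mild aqueous acid opens F2 to the tertiary α-ketol F3.
3. Hydroxy-directed reduction with Me4NBH(OAc)3 (MeCN/AcOH, −20 °C) touches only the ketone next to the free hydroxyl and not the enone, giving the 1,2-diol F4.
4. Glycol cleavage with NaIO4 (THF/H2O) delivers keto aldehyde 18 directly.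

**Further compounds**

F0 | step 10 | none | none
F1 | step 14 | 1-chloroalkyl senecioate, C6–CH2–CH(Cl)–OC(=O)CH=C(CH3)2, mixture at the chlorine-bearing carbon | CC(=O)C[C@H]1C(=O)C(CO[Si](C)(C)C(C)(C)C)=CC[C@](C)(CCC=C(C)C)[C@H]1CC(Cl)OC(=O)C=C(C)C
F2 | step 11 | silyloxy epoxide of 14, epoxide face not defined | C1[C@H]2C(=O)C(CO[Si](C)(C)C(C)(C)C)=CC[C@](C)(CCC=C(C)C)[C@H]2CC3(O[Si](C)(C)C(C)(C)C)OC13C
F3 | step 11 | tertiary α-ketol, ring ketone on the C6 side and C(OH)(CH3) on the C7 side | C1[C@H]2C(=O)C(CO[Si](C)(C)C(C)(C)C)=CC[C@](C)(CCC=C(C)C)[C@H]2CC(=O)C1(C)O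
F4 | step 11 | 1,2-diol from F3 | C1[C@H]2C(=O)C(CO[Si](C)(C)C(C)(C)C)=CC[C@](C)(CCC=C(C)C)[C@H]2CC(O)C1(C)O
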